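## The problem

Target 17 is a flavone with no stereocentre: benzene ring A is fused to the 4-pyranone ring C, ring B sits on C2, and the whole difficulty is regiochemical. Six oxygen substituents sit on the skeleton, four as methyl ethers (C3, C7, C8, C2') and two as free phenols (C5, C4'), and the synthesis must end with exactly these two unmasked. Ring A has to carry the 5,7,8 pattern and not the isomeric 5,6,7 pattern, which comes down to which ortho oxygen of a 1,2,3,5-tetraoxygenated benzene becomes O1. Ring C is fully substituted, and its C3 oxygen cannot be added late by electrophilic attack without also touching the electron-rich C6 position. The sensitive points are the pyranone, which hard nucleophiles open at C2, the electron-rich phenols, and any 2-aryl-3-oxybenzofuran on the way, which autoxidises at C2. The enabling feature is C3 itself, a single carbon that bears only a heteroatom and lies between C2 and the C4 carbonyl. If it is taken out, C2 and C4 close up to the enol ether double bond of a 2-aryl-3-silyloxybenzofuran, and a dihalocarbene can put that carbon back with a halogen on it as the handle for the methoxyl.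

## Retrosynthesis

**17 from 16.** The O–CH3 bond at C5 and the O–benzyl bond at C4' are cut last. The C5 methyl ether is the only one peri to the C4 carbonyl, so a chelating Lewis acid can tell it apart from the other four. Ring A can therefore come from a symmetrical tetramethyl ether, with no early regioselective protection. Benzyl on C4' falls to the same reagent. The forward step must spare the C3, C7, C8 and C2' methoxyls.

**16 from 13 through 15.** The C3–O bond is cut. The methyl ether 16 comes from flavonol 15, and 15 from the 3-bromoflavone 13 through the boronate 14. Direct displacement of bromide by methoxide is avoided because alkoxides attack C2 of a 3-halochromone. The C–B/C–O sequence uses only acetate and buffered peroxide. The forward step asks for borylation of a hindered α-carbonyl vinylic bromide without loss of boron before oxidation.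

**13 from 9 and bromoform 10 (key step).** The C2–C3 and C3–C4 bonds are cut and C3 leaves as dibromocarbene. The six-membered ring C shrinks to the furan ring of the silyl enol ether 9. Compared with aldol or Claisen closures of ring C, this cut creates C3 as one atom in a fixed position and leaves a halogen there as a handle for oxygen. The precursor 9 is one ring atom smaller and is reached by a single aryl–carbon coupling. The forward reaction must cyclopropanate the tetrasubstituted C2=C3 bond of 9 (gem-dibromocyclopropane 11) and open it at the fusion bond (pyrylium ion 12).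

**9 from 5 and 7.** The C2–C1' bond is cut. The benzofuranone 5 and the ring B bromide 7 are joined by enolate arylation, and the resulting enolate 8 is silylated on oxygen. The neighbouring cut, building the aryl group in before furanone closure, would need an α-halo arylacetic acid derivative of an electron-rich arene. The forward step asks for monoarylation and O-silylation without isolating the air-sensitive ketone.

**5 from 1 and 2; 7 from 6.** The O1–C2 and C3–C3a bonds of 5 are cut. The two free positions of symmetrical 1 are equivalent, so acylation with chloroacetyl chloride 2 can give only ketone 3. Cleavage of the flanked ortho methoxyl gives phenol 4, which closes onto the chloromethyl group. The only selectivity asked is which ortho methoxyl is freed. Bromide 7 is the benzyl ether of commercial phenol 6.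

## Roads not taken

Alternative 1: The cut is at C1'–C2 and C2–C3, with C2 taken out as carbon monoxide A3. This leaves the ring A ketone A2, 2-methoxy-1-[3,4,6-trimethoxy-2-(methoxymethoxy)phenyl]ethan-1-one, and bromide 7. Forward, the sodium enolate of A2 (from NaN(SiMe3)2), 7 and A3 would combine under Pd(dba)2 (zerovalent palladium) and 1,3-bis(diphenylphosphino)propane to give the 2-methoxy-1,3-diketone A1. Acid would then remove the acetal and cyclodehydrate to 16.
- Merits: it is convergent, the C3 methoxyl is present from the start, and no carbon–bromine to carbon–oxygen exchange is needed. It would reach 16 in about two steps fewer than the chosen plan, and in step count it is the better route.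
- Weak points: 7 is electron-rich and ortho-substituted, so oxidative addition is slow and is slowed further by A3. Direct arylation without insertion and O-aroylation compete. A1 is more acidic than A2 and can be aroylated again. A2 needs the same ortho-demethylation as step 1 plus a protection step.
- Comparison: the chosen plan offers two-component steps throughout, a single-atom insertion whose regiochemistry cannot vary, and no toxic gas under pressure.

Alternative 2: The cut goes through ring A at C4a–C5 and C8–C8a. The tetraoxygenated diene A4, (3Z)-1,3,4-trimethoxy-1-(trimethylsilyloxy)buta-1,3-diene, and the bromoalkyne A5, methyl 3-bromoprop-2-ynoate, would undergo a Diels–Alder cycloaddition. Loss of methanol from the adduct would give the benzoate A6, methyl 2-bromo-6-hydroxy-3,4-dimethoxybenzoate.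
- Merits: the ring A pattern is set by the polarity match between the ketene acetal carbon of A4 and the ester-bearing carbon of A5. The C5 hydroxyl emerges free and distinct from the C7 and C8 methyl ethers. In this respect it is better than the chosen plan, which depends on a selective peri-demethylation at the end.
- Weak points: ring A is not the hard part of 17, since 1 already has the right pattern. A4 is a hydrolytically labile ketene acetal that needs several steps, and A5 must itself be made from methyl propiolate. After A6 the hindered C8a–Br bond must still be exchanged for oxygen, and all of ring C, including the C3 methoxyl, remains to be built.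
- Comparison: the route would be clearly longer. The chosen plan buys ring A and spends its steps on ring C.

Alternative 3: The cut is at C4a–C8a. A masked open-chain triketo ester would be folded by Mg(OMe)2 in methanol in a Claisen condensation to the α-methoxychalcone A7, (Z)-3-[4-(benzyloxy)-2-methoxyphenyl]-1-(2,4-dihydroxy-3,6-dimethoxyphenyl)-2-methoxyprop-2-en-1-one. Ring C would then be closed oxidatively.
- Merits: it follows the biosynthesis, uses no palladium, and A7 holds every carbon of 17 with the C3 and C8 methoxyls in place.
- Weak points: the chain is long to assemble and needs masks. Pyranone formation and aldol folding compete with the Claisen mode. A7 has a free C7 hydroxyl that must be methylated selectively. Oxidative closure of a chalcone with a 6'-methoxyl tends toward the aurone. The final peri-demethylation is still needed.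
- Comparison: it has no advantage in length or certainty over the chosen plan.

Key step: step 5

Assumption: the AlCl3-mediated ortho-demethylation in step 1 is taken to follow the usual preference for the methoxyl flanked by the acyl group and a second methoxyl, giving 4 and not its 6-hydroxy isomer.

## Route

Step 1
Reactants: 1 1,2,3,5-tetramethoxybenzene; 2 chloroacetyl chloride
Product: 4 2-chloro-1-(2-hydroxy-3,4,6-trimethoxyphenyl)ethan-1-one, via 2-chloro-1-(2,3,4,6-tetramethoxyphenyl)ethan-1-one 3 (not isolated)
Conditions: AlCl3 (2.5 equiv), CH2Cl2, 0 °C to rt; then aq. HCl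
Reagents that add atoms: none
Why: Friedel–Crafts acylation at the only kind of free position of symmetrical 1 should give 3; AlCl3 chelated to the ketone should then cleave the ortho methoxyl that is twisted out of plane between acyl and methoxy groups, the usual outcome for 2,3,4-trialkoxyaryl ketones.

Step 2
Reactants: 4 2-chloro-1-(2-hydroxy-3,4,6-trimethoxyphenyl)ethan-1-one
Product: 5 4,6,7-trimethoxy-1-benzofuran-3(2H)-one
Conditions: NaOAc, EtOH, reflux
Reagents that add atoms: none
Why: Intramolecular Williamson O-alkylation (5-exo-tet) of the phenoxide by the α-chloroketone is the standard coumaranone closure; acetate is too weak a base to cause self-condensation of 5.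

Step 3
Reactants: 6 4-bromo-3-methoxyphenol
Product: 7 4-(benzyloxy)-1-bromo-2-methoxybenzene
Conditions: BnBr, K2CO3, DMF, rt
Reagents that add atoms: benzyl bromide, BrCc1ccccc1
Why: Williamson ether synthesis; the benzyl ether should survive strong base, carbene, palladium catalysis and peroxide and is removed by the BCl3 that also frees the C5 hydroxyl.

Step 4
Reactants: 5 4,6,7-trimethoxy-1-benzofuran-3(2H)-one; 7 4-(benzyloxy)-1-bromo-2-methoxybenzene
Product: 9 tert-butyl({2-[4-(benzyloxy)-2-methoxyphenyl]-4,6,7-trimethoxy-1-benzofuran-3-yl}oxy)dimethylsilane, via sodium 2-aryl-4,6,7-trimethoxy-1-benzofuran-3-olate 8 (not isolated)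
Conditions: NaOtBu (2.5 equiv), Pd(OAc)2 (cat.), XPhos (cat.), toluene, 80 °C; then TBSCl (2 equiv), THF, 0 °C to rt
Reagents that add atoms: tert-butyldimethylsilyl chloride, CC(C)(C)[Si](C)(C)Cl
Why: Buchwald–Hartwig–Miura α-arylation of the fully formed ketone enolate with a bulky biarylphosphine suited to electron-rich ortho-substituted bromides; the product is more acidic than 5 and stays as the aromatic benzofuran-3-olate 8, which blocks a second arylation. O-Silylation of this hard oxygen nucleophile in the same flask should avoid isolating the autoxidation-prone 2-arylbenzofuranone.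

Step 5
Reactants: 9 tert-butyl({2-[4-(benzyloxy)-2-methoxyphenyl]-4,6,7-trimethoxy-1-benzofuran-3-yl}oxy)dimethylsilane; 10 bromoform
Product: 13 2-[4-(benzyloxy)-2-methoxyphenyl]-3-bromo-5,7,8-trimethoxy-4H-chromen-4-one, via gem-dibromocyclopropane adduct 11 (not isolated), via 3-bromo-4-silyloxybenzopyrylium bromide 12 (not isolated)
Conditions: KOtBu (3 equiv), CHBr3 (2 equiv), toluene–hexane, −20 °C to rt; then 1 M HCl, THF, rt
Reagents that add atoms: none
Why: KOtBu converts bromoform by α-elimination into dibromocarbene, an electrophilic singlet carbene that should add in a concerted [2+1] step to the most electron-rich π bond, the C2=C3 enol ether bond of 9, giving the gem-dibromocyclopropane 11. The fusion bond of 11 (the old C2–C3 bond) should then break in a disrotatory two-electron electrocyclic opening as the endo bromide leaves, so the carbene carbon ends up bonded to C2 and to the silyloxy carbon (the new C2–C3 and C3–C4 bonds) within the benzopyrylium ion 12, stabilised by O1 and the silyloxy oxygen. tert-Butoxide should remove the silyl group from 12 and the C4 carbonyl appears. The closest known reactions are the dihalocarbene ring expansion of cyclic silyl enol ethers to α-halo enones and the Ciamician–Dennstedt-type expansion of benzofurans to 3-halochromenes; here both driving forces act on the same bond. Ring C therefore forms by one-carbon ring expansion of the furan (cyclopropanation, then electrocyclic opening) and not by a cyclisation. No stereocentre is created in 13; the two in racemic, necessarily cis-fused 11 are lost on opening. The step needs chemoselectivity for the enol ether over the alkoxyarene rings and the benzyl ether, secured by the much higher nucleophilicity of the doubly oxygen-substituted double bond, and regioselective opening, secured because only cleavage of the fusion bond gives an oxygen-stabilised aromatic cation. Any 2-tert-butoxychromene formed by alkoxide capture of 12 should converge on 13 in the acidic work-up.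

Step 6
Reactants: 13 2-[4-(benzyloxy)-2-methoxyphenyl]-3-bromo-5,7,8-trimethoxy-4H-chromen-4-one
Product: 15 2-[4-(benzyloxy)-2-methoxyphenyl]-3-hydroxy-5,7,8-trimethoxy-4H-chromen-4-one, via flavone 3-pinacolboronate 14 (not isolated)
Conditions: B2pin2, Pd(dppf)Cl2 (cat.), KOAc, 1,4-dioxane, 90 °C; then 30% aq. H2O2, aq. NaHCO3, THF, 0 °C to rt
Reagents that add atoms: hydrogen peroxide, OO
Why: Miyaura borylation of the activated C3–Br bond uses only acetate, which does not open the pyranone; oxidation of the C–B bond by hydroperoxide (1,2-shift from boron to oxygen) in the same flask should give the flavonol before protodeboronation can intervene.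

Step 7
Reactants: 15 2-[4-(benzyloxy)-2-methoxyphenyl]-3-hydroxy-5,7,8-trimethoxy-4H-chromen-4-one
Product: 16 2-[4-(benzyloxy)-2-methoxyphenyl]-3,5,7,8-tetramethoxy-4H-chromen-4-one
Conditions: MeI, K2CO3, acetone, reflux
Reagents that add atoms: iodomethane, CI
Why: Williamson O-methylation of the acidic flavonol hydroxyl, the only free hydroxyl in 15.

Step 8
Reactants: 16 2-[4-(benzyloxy)-2-methoxyphenyl]-3,5,7,8-tetramethoxy-4H-chromen-4-one
Product: 17 5-hydroxy-2-(4-hydroxy-2-methoxyphenyl)-3,7,8-trimethoxy-4H-chromen-4-one (5,4'-dihydroxy-3,7,8,2'-tetramethoxyflavone)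
Conditions: BCl3 (excess), C6HMe5, CH2Cl2, −78 °C to 0 °C; then MeOH, aq. NaHCO3
Reagents that add atoms: none
Why: BCl3 should cleave the benzyl ether at low temperature, with the benzyl cation trapped by pentamethylbenzene, and on warming cleave the C5 methyl ether through a six-membered boron chelate with the C4 carbonyl. The C3 methoxyl could only form a five-membered chelate and the C7, C8 and C2' methoxyls none, so they should survive.

## Compound list

1 | 1,2,3,5-tetramethoxybenzene | COc1cc(OC)c(OC)c(OC)c1 | starting material
2 | chloroacetyl chloride | ClCC(=O)Cl | starting material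
3 | 2-chloro-1-(2,3,4,6-tetramethoxyphenyl)ethan-1-one | COc1cc(OC)c(C(=O)CCl)c(OC)c1OC | intermediate (not isolated)
4 | 2-chloro-1-(2-hydroxy-3,4,6-trimethoxyphenyl)ethan-1-one | COc1cc(OC)c(C(=O)CCl)c(O)c1OC | intermediate
5 | 4,6,7-trimethoxy-1-benzofuran-3(2H)-one | COc1cc(OC)c2c(c1OC)OCC2=O | intermediate
6 | 4-bromo-3-methoxyphenol | COc1cc(O)ccc1Br | starting material
7 | 4-(benzyloxy)-1-bromo-2-methoxybenzene | COc1cc(OCc2ccccc2)ccc1Br | intermediate
8 | sodium 2-[4-(benzyloxy)-2-methoxyphenyl]-4,6,7-trimethoxy-1-benzofuran-3-olate | [Na+].[O-]c1c(-c2ccc(OCc3ccccc3)cc2OC)oc2c(OC)c(OC)cc(OC)c12 | intermediate (not isolated)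
9 | tert-butyl({2-[4-(benzyloxy)-2-methoxyphenyl]-4,6,7-trimethoxy-1-benzofuran-3-yl}oxy)dimethylsilane | COc1cc(OC)c2c(O[Si](C)(C)C(C)(C)C)c(-c3ccc(OCc4ccccc4)cc3OC)oc2c1OC | intermediate
10 | bromoform | BrC(Br)Br | starting material
11 | tert-butyl({1a-[4-(benzyloxy)-2-methoxyphenyl]-1,1-dibromo-3,4,6-trimethoxy-1a,6b-dihydro-1H-cyclopropa[b][1]benzofuran-6b-yl}oxy)dimethylsilane (racemic; the cis ring fusion is the only one possible) | COc1cc(OC)c2c(c1OC)OC1(c3ccc(OCc4ccccc4)cc3OC)C(Br)(Br)C21O[Si](C)(C)C(C)(C)C | intermediate (not isolated)
12 | 2-[4-(benzyloxy)-2-methoxyphenyl]-3-bromo-4-[(tert-butyldimethylsilyl)oxy]-5,7,8-trimethoxychromenylium bromide | COc1cc(OCc2ccccc2)ccc1-c1[o+]c2c(OC)c(OC)cc(OC)c2c(O[Si](C)(C)C(C)(C)C)c1Br.[Br-] | intermediate (not isolated)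
13 | 2-[4-(benzyloxy)-2-methoxyphenyl]-3-bromo-5,7,8-trimethoxy-4H-chromen-4-one | COc1cc(OCc2ccccc2)ccc1-c1oc2c(OC)c(OC)cc(OC)c2c(=O)c1Br | intermediate
14 | 2-[4-(benzyloxy)-2-methoxyphenyl]-5,7,8-trimethoxy-3-(4,4,5,5-tetramethyl-1,3,2-dioxaborolan-2-yl)-4H-chromen-4-one | COc1cc(OCc2ccccc2)ccc1-c1oc2c(OC)c(OC)cc(OC)c2c(=O)c1B1OC(C)(C)C(C)(C)O1 | intermediate (not isolated)
15 | 2-[4-(benzyloxy)-2-methoxyphenyl]-3-hydroxy-5,7,8-trimethoxy-4H-chromen-4-one | COc1cc(OCc2ccccc2)ccc1-c1oc2c(OC)c(OC)cc(OC)c2c(=O)c1O | intermediate
16 | 2-[4-(benzyloxy)-2-methoxyphenyl]-3,5,7,8-tetramethoxy-4H-chromen-4-one | COc1cc(OCc2ccccc2)ccc1-c1oc2c(OC)c(OC)cc(OC)c2c(=O)c1OC | intermediate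
17 | 5-hydroxy-2-(4-hydroxy-2-methoxyphenyl)-3,7,8-trimethoxy-4H-chromen-4-one | COc1cc(O)ccc1-c1oc2c(OC)c(OC)cc(O)c2c(=O)c1OC | target

## Step count and risks

Total step count: 8. Longest linear sequence: 7 (steps 1, 2, 4, 5, 6, 7, 8 from 1 to 17); step 3 is the side branch.

**Step 5 (key step).** The most likely failure is loss of the silyl group to tert-butoxide before the carbene arrives; the free enolate would then be attacked at C2 without ring expansion. Incomplete cyclopropanation of the crowded tetrasubstituted double bond is the second risk. The fallback gives up the ring expansion and builds ring C by Baker–Venkataraman chemistry, setting out from 1 and 7 and returning at 16. Friedel–Crafts acylation of 1 with methoxyacetyl chloride and AlCl3 would give, through 2-methoxy-1-(2,3,4,6-tetramethoxyphenyl)ethan-1-one F1, the ortho-hydroxy ketone 1-(2-hydroxy-3,4,6-trimethoxyphenyl)-2-methoxyethan-1-one F2. Bromide 7 would be converted by bromine–lithium exchange (n-BuLi) and CO2 into 4-(benzyloxy)-2-methoxybenzoic acid F3. Steglich esterification would give 2-(2-methoxyacetyl)-3,5,6-trimethoxyphenyl 4-(benzyloxy)-2-methoxybenzoate F4. KOtBu would rearrange it to 1-[4-(benzyloxy)-2-methoxyphenyl]-3-(2-hydroxy-3,4,6-trimethoxyphenyl)-2-methoxypropane-1,3-dione F5, and TsOH in warm toluene would cyclodehydrate F5 to 16, making steps 6 and 7 unnecessary.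

**Step 4.** Oxidative addition of the electron-rich, ortho-substituted bromide may be slow, and the enolate 8 may be oxidised at C2 by traces of air before it is silylated. The fallback reverses the order, from 5 back to 9. Compound 5 would be silylated (TBSOTf, Et3N) to tert-butyl[(4,6,7-trimethoxy-1-benzofuran-3-yl)oxy]dimethylsilane F6. Its C2–H bond would then be arylated directly with 7 by concerted metalation–deprotonation (Pd(OAc)2, PCy3, pivalic acid, K2CO3, DMA), so the 2-aryl ketone never exists as a free species.

**Step 6.** Protodeboronation of 14, or hydrodebromination of 13 during the borylation, would both give the 3-unsubstituted flavone, because the C3–B bond lies α to a carbonyl. The fallback uses this outcome, from 13 back to 15. Bromine would be removed reductively (Pd(OAc)2, PPh3, HCO2Na) to give 2-[4-(benzyloxy)-2-methoxyphenyl]-5,7,8-trimethoxy-4H-chromen-4-one F7. F7 would be lithiated at C3 with LiN(iPr)2 at −78 °C, trapped with B(OMe)3 and oxidised cold with H2O2 to 15. This is the established C3 lithiation–boration–oxidation of flavones.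

**Step 8.** Over-cleavage (loss of the C3 or C8 methyl ether on warming) or Friedel–Crafts benzylation of ring A at C6 by the benzyl cation may occur. The fallback separates the two deprotections by mechanism, from 16 back to 17. Hydrogenolysis (H2, Pd/C, EtOAc) would give 2-(4-hydroxy-2-methoxyphenyl)-3,5,7,8-tetramethoxy-4H-chromen-4-one F8. AlCl3 in MeCN would then cleave only the chelated C5 methyl ether.

## Further compounds

F1 | step 5 | 2-methoxy-1-(2,3,4,6-tetramethoxyphenyl)ethan-1-one | COCC(=O)c1c(OC)c(OC)c(OC)cc1OC
F2 | step 5 | 1-(2-hydroxy-3,4,6-trimethoxyphenyl)-2-methoxyethan-1-one | COCC(=O)c1c(O)c(OC)c(OC)cc1OC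
F3 | step 5 | 4-(benzyloxy)-2-methoxybenzoic acid | COc1cc(OCc2ccccc2)ccc1C(=O)O
F4 | step 5 | 2-(2-methoxyacetyl)-3,5,6-trimethoxyphenyl 4-(benzyloxy)-2-methoxybenzoate | COCC(=O)c1c(OC(=O)c2ccc(OCc3ccccc3)cc2OC)c(OC)c(OC)cc1OC
F5 | step 5 | 1-[4-(benzyloxy)-2-methoxyphenyl]-3-(2-hydroxy-3,4,6-trimethoxyphenyl)-2-methoxypropane-1,3-dione (racemic, enolisable) | COC(C(=O)c1ccc(OCc2ccccc2)cc1OC)C(=O)c1c(O)c(OC)c(OC)cc1OC
F6 | step 4 | tert-butyl[(4,6,7-trimethoxy-1-benzofuran-3-yl)oxy]dimethylsilane | COc1cc(OC)c2c(O[Si](C)(C)C(C)(C)C)coc2c1OC
F7 | step 6 | 2-[4-(benzyloxy)-2-methoxyphenyl]-5,7,8-trimethoxy-4H-chromen-4-one | COc1cc(OCc2ccccc2)ccc1-c1cc(=O)c2c(OC)cc(OC)c(OC)c2o1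
F8 | step 8 | 2-(4-hydroxy-2-methoxyphenyl)-3,5,7,8-tetramethoxy-4H-chromen-4-one | COc1cc(O)ccc1-c1oc2c(OC)c(OC)cc(OC)c2c(=O)c1OC
A1 | alternative 1 | 1-[4-(benzyloxy)-2-methoxyphenyl]-2-methoxy-3-[3,4,6-trimethoxy-2-(methoxymethoxy)phenyl]propane-1,3-dione (racemic, enolisable) | COCOc1c(OC)c(OC)cc(OC)c1C(=O)C(OC)C(=O)c1ccc(OCc2ccccc2)cc1OC
A2 | alternative 1 | 2-methoxy-1-[3,4,6-trimethoxy-2-(methoxymethoxy)phenyl]ethan-1-one | COCOc1c(OC)c(OC)cc(OC)c1C(=O)COC
A3 | alternative 1 | carbon monoxide | [C-]#[O+]
A4 | alternative 2 | (3Z)-1,3,4-trimethoxy-1-(trimethylsilyloxy)buta-1,3-diene (geometry at C1=C2 not defined) | CO/C=C(OC)/C=C(OC)O[Si](C)(C)C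
A5 | alternative 2 | methyl 3-bromoprop-2-ynoate | COC(=O)C#CBr
A6 | alternative 2 | methyl 2-bromo-6-hydroxy-3,4-dimethoxybenzoate | COC(=O)c1c(O)cc(OC)c(OC)c1Br
A7 | alternative 3 | (Z)-3-[4-(benzyloxy)-2-methoxyphenyl]-1-(2,4-dihydroxy-3,6-dimethoxyphenyl)-2-methoxyprop-2-en-1-one | COc1cc(O)c(OC)c(O)c1C(=O)/C(OC)=C/c1ccc(OCc2ccccc2)cc1OC
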